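Remark (assumption): the SMILES contains no stereocentre, stereogenic axis or stereogenic double bond, so the target is achiral and there is no enantiomer to select; it is drawn as one of several rapidly interconverting enol tautomers, and all triones below are drawn in the same tautomer.

## Structural features

The target (C36H44O12, the constitution of filixic acid BBB) is a linear trimer of three butanoyl-bearing six-membered rings joined by two CH2 bridges. The central ring A is a fully substituted benzene with butanoyl at C1, OH at C2, C4 and C6, and one bridging CH2 at each of C3 and C5. Each outer ring B is a non-aromatic 2-butanoyl-3,5-dihydroxy-4,4-dimethylcyclohexa-2,5-dien-1-one (an enolised β,β'-triketone, i.e. a dearomatised phloroglucinol) that carries the bridge at C6 and a quaternary gem-dimethyl carbon at C4. C4 of ring B bears two identical methyl groups, so the problem is purely one of constitution and chemoselectivity. Each bridge CH2 lies between a vinylogous acid and an electron-rich phenol, so the bridges can cleave by retro-Michael reaction in alkali and scramble; the polyenol array is strongly acidic, chelates metals and is sensitive to oxidants, and the ring–acyl bonds can suffer retro-Claisen cleavage in hot base. The real difficulty is to form two unsymmetrical A–CH2–B bridges and no A–CH2–A or B–CH2–B bridge, although rings A and B are both carbon nucleophiles, and to stop the C-methylation of ring B at the right level. The key step exploits the position of the bridge carbon on C6 of ring B, between C1=O and the C5 enol: the bridge CH2 is the dehydrogenated form of a C6–CH3 group, and removal of two hydrogens makes it the terminus of a 6-methylidene-1,5-dione acceptor that the two free carbons C3 and C5 of ring A can attack.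

## Logic of the disconnections

8 is cut at the two bonds between the bridge carbons and C3/C5 of ring A, each bridge carbon staying on ring B as a C6-methyl group; this gives 3 and two molecules of 5. The cut is made here because the roles are then fixed by structure: only 5 can become an electrophile (as 6), only 3 can act as a ring-carbon nucleophile, and no free C1 reagent is present, so only A–CH2–B bridges can form. The gain is that a C36 trimer falls to two small compounds, one of which is the precursor of the other. The demand on the forward step is a dehydrogenation of the C6–CH3 of 5 that spares 3, 7 and 8, and a capture of 6 by ring carbon (first giving 7, then 8) that is faster than self-reaction of 6. In one sentence: the route is a twofold dehydrogenative coupling in which the C6-methyl group of 5 is oxidised to 6 and captured by both free ring carbons of 3.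

5 is cut at its three C–CH3 bonds (two at C4, one at C6), which leads back to 3 and three molecules of 4. The cut is made here because all ring-B carbons that are not part of the arene, including the later bridge carbon, then come from one reagent in one operation; the "extra" third methyl group, a nuisance in the classical approach, is the functional handle here. The gain is the loss of the quaternary centre and of the dearomatised ring. The demand is C- over O-alkylation and a stop after three methyl groups.

3 is cut at the aryl–C(=O) bond, giving 1 and 2. The three ring positions of 1 are equivalent, so no regiochemistry has to be controlled; the gain is the loss of the side chain. The demand is mono-acylation.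

## Other disconnections considered

Alternative 1: This is the first disconnection that comes to mind. Both bonds of each bridge are cut, so that the bridge carbons come from formaldehyde. The forward key step is a base-mediated three-component condensation of 2-butanoyl-3,5-dihydroxy-4,4-dimethylcyclohexa-2,5-dien-1-one A1 (two equivalents), 3 and formaldehyde. A free bifunctional C1 electrophile is here offered at once to three nucleophilic ring carbons (C6 of A1, C3 and C5 of 3). On mechanistic grounds the homodimer 6,6'-methylenebis(2-butanoyl-3,5-dihydroxy-4,4-dimethylcyclohexa-2,5-dien-1-one) A2 and aryl–CH2–aryl oligomers must compete, and the alkaline medium allows bridge scrambling by retro-Michael reaction. A1 also requires the ring methylation to be stopped at two methyl groups with a free, highly nucleophilic C6–H. The chosen plan encodes the electrophile in one partner and uses the third methyl group productively.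

Alternative 2: The two C–CH3 bonds that complete the quaternary carbons are cut last (late dearomatisation). The forward key step is a twofold dearomative C-methylation of the all-aromatic trimer 1-[3,5-bis[(3-butanoyl-2,4,6-trihydroxy-5-methylphenyl)methyl]-2,4,6-trihydroxyphenyl]butan-1-one A3. Each outer ring of A3 offers two alkylatable ring carbons flanked by two OH groups (C–CH3 and C–CH2Ar), and the central ring offers two more, so site selectivity has no structural basis. The methylation needs alkoxide, which is the condition under which the bridges equilibrate. A3 would itself have to come from a statistically controlled formaldehyde bridging. The chosen plan dearomatises before any bridge exists.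

Alternative 3: The same bridges are cut on the other side (C6 of ring B–CH2), with the bridge carbons stored as aromatic methyl groups in 1-(2,4,6-trihydroxy-3,5-dimethylphenyl)butan-1-one A4. The forward key step is oxidation of A4 to its o-quinone methide 2-butanoyl-3,5-dihydroxy-4-methyl-6-methylidenecyclohexa-2,4-dien-1-one A5 and capture by A1, run twice. Here the nucleophile A1 is the strongest acid and the most easily oxidised enolate in the flask, while the aromatic methyl of A4 requires a higher potential, so oxidant and polarity work against each other. Two differently methylated building blocks (A1 and A4) would also be needed, which makes the route longer. In the chosen plan the most oxidisable species is the intended electrophile precursor.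

Key step: step 3

## Route

Step 1
Reactants: 1 phloroglucinol (benzene-1,3,5-triol); 2 butanoyl chloride
Product: 3 1-(2,4,6-trihydroxyphenyl)butan-1-one
Conditions: AlCl3 (4 equiv), PhNO2, rt → 60 °C; then ice/1 M HCl
Reagents that add atoms: butanoyl chloride (2), CCCC(=O)Cl
Why: Friedel–Crafts C-acylation of the C3-symmetric triol, whose three ring positions are equivalent; the first acyl group, chelated to aluminium through the ortho-phenoxides, deactivates the ring against a second acylation, and any aryl ester formed at oxygen should be carried on to the ketone by Fries rearrangement under the same conditions.

Step 2
Reactants: 3 1-(2,4,6-trihydroxyphenyl)butan-1-one; 4 iodomethane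
Product: 5 2-butanoyl-3,5-dihydroxy-4,4,6-trimethylcyclohexa-2,5-dien-1-one
Conditions: NaOMe (4 equiv), MeI (3.1 equiv), MeOH, 0 °C → rt; then 1 M HCl
Reagents that add atoms: iodomethane (4), CI
Why: Dearomative C-methylation of the phloroglucinol phenoxide: in methanol the hydrogen-bonded oxygens are shielded and the soft electrophile is taken at ring carbon, two methyl groups entering at one free ring carbon (the later C4, which breaks aromaticity and forms the quaternary, non-stereogenic centre) and one at the other (the later C6); both orders of alkylation converge on 5. The delocalised trione enolate of 5 is a weak nucleophile, so with 3.1 equiv of MeI the fourth methylation should stay minor.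

Step 3
Reactants: 5 2-butanoyl-3,5-dihydroxy-4,4,6-trimethylcyclohexa-2,5-dien-1-one (2.5 equiv); 3 1-(2,4,6-trihydroxyphenyl)butan-1-one (1.0 equiv)
Product: 8 6,6'-[(5-butanoyl-2,4,6-trihydroxy-1,3-phenylene)bis(methylene)]bis(2-butanoyl-3,5-dihydroxy-4,4-dimethylcyclohexa-2,5-dien-1-one) (the target), via methylidene trione 6 (not isolated), via mono-bridged dimer 7 (not isolated)
Conditions: TEMPO (20 mol %), Ag2O (2.2 equiv, in portions), THF (0.02 M), 0 °C → rt, dark, Ar; filtration through Celite, wash with 0.5 M HCl
Reagents that add atoms: none
Why: The vinylogous acid 5 (expected pKa about 4–5, against about 8 for 3) is deprotonated on Ag2O and its enolate is oxidised by one electron to a radical delocalised over C2 and C6; TEMPO removes a hydrogen atom from the C6-methyl group of this radical to give 6, and Ag2O reoxidises the hydroxylamine to TEMPO. 6 is a doubly activated 2-methylidene-1,3-dione (an o-quinone methide equivalent) and is attacked at its CH2 terminus by the free ring carbon C3 of 3 in a Friedel–Crafts-type Michael addition; tautomerisation restores the arene and the enolised trione to give 7, whose remaining ring CH (C5, still flanked by two OH groups) repeats the addition with a second 6 to give 8. The closest known reaction types are the TEMPO/Ag2O dehydrogenation of C-methylated dearomatised acylphloroglucinols to methylidene triones (otherwise trapped by alkenes in hetero-Diels–Alder reactions) and the twofold Michael addition of acylphloroglucinols to alkylidene cyclic triones that gives trimeric acylphloroglucinols. No ring is closed and no stereocentre is formed. The step needs chemoselective oxidation of 5 in the presence of 3, 7 and 8: only 5 is present as an easily oxidised enolate while 3 stays largely neutral, the trione units of 7 and 8 are clamped by hydrogen bonds to the flanking phenols and carry a bulkier C6 substituent, and 5 is kept in excess over the portionwise added oxidant to the end. Only hetero-bridges can form, because no free C1 electrophile is present, 3 can only be a nucleophile and C6 of 5 is blocked by its methyl group. Adducts of 6 at that blocked carbon or at oxygen cannot enolise or rearomatise and can revert by retro-Michael reaction, whereas the C-adducts 7 and 8 are fixed by rearomatisation. Hetero-Diels–Alder dimerisation of 6 is held back by its low stationary concentration in the presence of the full amount of 3.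

## Compound list

1 | phloroglucinol (benzene-1,3,5-triol) | Oc1cc(O)cc(O)c1 | starting material
2 | butanoyl chloride | CCCC(=O)Cl | starting material
3 | 1-(2,4,6-trihydroxyphenyl)butan-1-one | CCCC(=O)c1c(O)cc(O)cc1O | intermediate
4 | iodomethane | CI | starting material
5 | 2-butanoyl-3,5-dihydroxy-4,4,6-trimethylcyclohexa-2,5-dien-1-one | CCCC(=O)C1=C(O)C(C)(C)C(O)=C(C)C1=O | intermediate
6 | 2-butanoyl-3-hydroxy-4,4-dimethyl-6-methylidenecyclohex-2-ene-1,5-dione (not isolated) | CCCC(=O)C1=C(O)C(C)(C)C(=O)C(=C)C1=O | intermediate
7 | 2-butanoyl-6-[(3-butanoyl-2,4,6-trihydroxyphenyl)methyl]-3,5-dihydroxy-4,4-dimethylcyclohexa-2,5-dien-1-one (not isolated) | CCCC(=O)C1=C(O)C(C)(C)C(O)=C(Cc2c(O)cc(O)c(C(=O)CCC)c2O)C1=O | intermediate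
8 | 6,6'-[(5-butanoyl-2,4,6-trihydroxy-1,3-phenylene)bis(methylene)]bis(2-butanoyl-3,5-dihydroxy-4,4-dimethylcyclohexa-2,5-dien-1-one) | CCCC(=O)C1=C(O)C(C)(C)C(O)=C(Cc2c(O)c(CC3=C(O)C(C)(C)C(O)=C(C(=O)CCC)C3=O)c(O)c(C(=O)CCC)c2O)C1=O | target

## Step count and least certain steps

Total step count: 3. Longest linear sequence: 3 steps (1 → 3 → 5 → 8); 3 enters twice, as precursor of 5 and as the central building block.

Step 3 (key step). The most likely failure is over-oxidation of the bridged trione units and oxidative degradation of the phenol, because the oxidant cannot distinguish sharply between the enolate of 5 and the enolates of 7 and 8. Self-capture of the methylidene trione (hetero-Diels–Alder dimerisation, or attack by the enolate of 5) is also possible, because the acceptor is generated next to its own precursor. An incomplete second coupling would leave the reaction at the mono-bridged stage. The fallback releases 6 without any oxidant; it sets out from 3 and 4 and comes back to the route at 6 (formed in the flask) and so at 8. 3 would be C-methylated with only two equivalents of 4 (NaOMe, MeOH) to 2-butanoyl-3,5-dihydroxy-4,4-dimethylcyclohexa-2,5-dien-1-one F1 (identical with A1). F1 would be aminomethylated at C6 with morpholine and aqueous formaldehyde (EtOH, rt) to the Mannich base 2-butanoyl-3,5-dihydroxy-4,4-dimethyl-6-(morpholin-4-ylmethyl)cyclohexa-2,5-dien-1-one F2, isolated as its zwitterion and freed from F1. Warming F2 (2.1 equiv) with 3 (1 equiv) in dioxane buffered with a little AcOH should expel morpholine by β-elimination, so that 6 is formed and captured via 7 to 8 as in step 3. The approach changes from C–H oxidation to an amine leaving group (Mannich base as o-quinone methide precursor), at the price of two more steps and the dimethylation problem of Alternative 1.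

Step 2. The most likely failure is loss of control over the degree of methylation (stopping after two or running on to four methyl groups), together with some O-methylation, because every methylation leaves an enolate or phenoxide that is still nucleophilic. The fallback puts the later bridge carbon into the arene from the start; it sets out from 2 and 4 and comes back at 5. Commercial 2-methylbenzene-1,3,5-triol F3 would be acylated with 2 (AlCl3, PhNO2) to 1-(2,4,6-trihydroxy-3-methylphenyl)butan-1-one F4, and F4 would be C-methylated with two equivalents of 4 (NaOMe, MeOH). Only two methylations are then needed, and both possible orders (first at the free ring carbon, or first at the methyl-bearing carbon) converge on 5.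

Step 1. The most likely failure is O-acylation and polyacylation, or incomplete conversion, because the product ties up the Lewis acid. The fallback is a Houben–Hoesch acylation, which is self-limiting; it sets out from 1 and comes back at 3. 1 would be treated with butanenitrile F5, ZnCl2 and dry HCl in Et2O at 0 °C, which precipitates 1-(2,4,6-trihydroxyphenyl)butan-1-iminium chloride F6; the cationic ketiminium group protects the ring from a second attack, and hydrolysis of F6 in hot water gives 3.

## Further compounds

F1 | step 3 | 2-butanoyl-3,5-dihydroxy-4,4-dimethylcyclohexa-2,5-dien-1-one | CCCC(=O)C1=C(O)C(C)(C)C(O)=CC1=O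
F2 | step 3 | 2-butanoyl-3,5-dihydroxy-4,4-dimethyl-6-(morpholin-4-ylmethyl)cyclohexa-2,5-dien-1-one | CCCC(=O)C1=C(O)C(C)(C)C(O)=C(CN2CCOCC2)C1=O
F3 | step 2 | 2-methylbenzene-1,3,5-triol (commercial starting material of the fallback) | Cc1c(O)cc(O)cc1O
F4 | step 2 | 1-(2,4,6-trihydroxy-3-methylphenyl)butan-1-one | CCCC(=O)c1c(O)cc(O)c(C)c1O
F5 | step 1 | butanenitrile (commercial starting material of the fallback) | CCCC#N
F6 | step 1 | 1-(2,4,6-trihydroxyphenyl)butan-1-iminium chloride | CCCC(=[NH2+])c1c(O)cc(O)cc1O.[Cl-]
A1 | alternative 1 | 2-butanoyl-3,5-dihydroxy-4,4-dimethylcyclohexa-2,5-dien-1-one | CCCC(=O)C1=C(O)C(C)(C)C(O)=CC1=O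
A2 | alternative 1 | 6,6'-methylenebis(2-butanoyl-3,5-dihydroxy-4,4-dimethylcyclohexa-2,5-dien-1-one) | CCCC(=O)C1=C(O)C(C)(C)C(O)=C(CC2=C(O)C(C)(C)C(O)=C(C(=O)CCC)C2=O)C1=O
A3 | alternative 2 | 1-[3,5-bis[(3-butanoyl-2,4,6-trihydroxy-5-methylphenyl)methyl]-2,4,6-trihydroxyphenyl]butan-1-one | CCCC(=O)c1c(O)c(Cc2c(O)c(C)c(O)c(C(=O)CCC)c2O)c(O)c(Cc2c(O)c(C)c(O)c(C(=O)CCC)c2O)c1O
A4 | alternative 3 | 1-(2,4,6-trihydroxy-3,5-dimethylphenyl)butan-1-one | CCCC(=O)c1c(O)c(C)c(O)c(C)c1O
A5 | alternative 3 | 2-butanoyl-3,5-dihydroxy-4-methyl-6-methylidenecyclohexa-2,4-dien-1-one | CCCC(=O)C1=C(O)C(C)=C(O)C(=C)C1=O
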